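Z splits two ways: one step sends it to J, which goes on to X, and the other sends it to E, which goes on to G.

all flasks: Z 0.12 M

| charge | time | remark |
|---|---|---|
| teal | 50 h | everything together in a closed stirred flask, run for 50 h |
| blue |  | one stirred flow tank at steady state, fed with the mixture as stated, mean residence time 50 h |
| amber | 50 h | a tube with plug flow, the mixed feed as stated, residence time 50 h |

    Z → J (k1 = 0.214 h⁻¹)
    Z → E (k2 = 0.0858 h⁻¹)
    J → X (k3 = 0.172 h⁻¹)
    E → G (k4 = 4.95 h⁻¹)

- the stated concentrations are those of everything mixed, before any reaction; amounts are the same in each set-up
- run time (teal): 50 h

- the set-up with the highest amount of G at the outlet or at the end, in percent of the Z put in ("none" if the first two lie within 2 percentage points) (teal / blue / amber / none)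
- amount of G at the outlet or at the end, in percent of the Z put in, teal
- amount of G at the outlet or at the end, in percent of the Z put in, blue
- amount of G at the outlet or at the end, in percent of the Z put in, amber

Ask first what the end state must be. E has a half-life of 0.140 h under its own step, shorter than the 2.31 h of Z under its two steps together, so what enters E passes on to G. The yield of G is therefore the branch share times the part of Z that has reacted. The branch share (the selectivity of this parallel pair) is the constant of Z to E over the sum of both constants of Z, 28.6%.

Two chemists differ on how fast that end is approached. The first measures by half-lives: 50 h is 21.6 half-lives of Z, so this view counts Z as fully reacted in the teal flask, the blue tank and the amber tube alike, and gives each 28.6%.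

The second says the blue tank holds Z at its outlet concentration. The sum constant times the residence time is 15.0, and the part of Z left is one over one plus that, 6.25%. My own reckoning sides with the second: the blue tank gives 26.8%, which is 1.8 percentage points below the share and inside the margin of 2 points.

The forecast takes the same side, with 28.6% for teal, 26.7% for blue, 28.6% for amber and best none, and says “E drains almost instantly to G”. Its blue figure is 0.10 points below mine.

The simulation gives 28.6% for teal, 26.7% for blue and 28.6% for amber, so best is none. The second chemist holds the blue tank, and the first view stands in the teal flask and the amber tube, where the yield equals the share. The blue tank keeps cZ at 0.00750 M, which is 6.25% of the Z charged. Strike out the step from Z to J in that tank, and the share rises from 28.6% to 100%, while the reacted part falls to 81.1%. With the passing of Z into J struck out, the amount of G at the outlet of the blue tank, in percent of the Z put in, is 80.8%.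

All constants are those of an exercise; the result is computed.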